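**Plan**

- The two silyl ethers come off last. Before that, ring C (O1, C2, C3, C4, C4a, C8a) is cut at C4a–C4, C4–C3 and O1–C2. Its carbonyl carbon C4 lies between the twofold-symmetric phloroglucinol ring A and the C3–C2 unit on ring B, so the ring maps onto an aryl iodide, CO and a terminal alkyne.
- The ring B alkyne is cut at C7''–C8'' (aldol), at O4'–C8'' (phenol alkylation by a bromoacetate) and at C2–C3 (aldehyde-to-alkyne homologation).
- Forward: syringaldehyde is alkylated and homologated to an arylacetylene acid, loaded on (R)-4-benzyloxazolidin-2-one and joined to silylated vanillin. Inversion, reduction, γ-acetylation and silylation then give the alkyne. Ring A comes from phloroglucinol, and ring C is closed last.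
- Stereochemistry: C8'' (S) is set by the auxiliary-controlled Evans syn-aldol. C7'' (R) is set by Mitsunobu inversion of the syn adduct, which converts the threo into the erythro (7''R,8''S) series.

Key step: step 12

Remark: the target is read as the erythro (anti) isomer, 7''R,8''S; (R)-4-benzyloxazolidin-2-one, methyl bromoacetate and dimethyl (1-diazo-2-oxopropyl)phosphonate are taken as commercial.

**Route**

Step 1
Reactants: 1 syringaldehyde; 2 methyl bromoacetate
Product: 3 methyl 2-(4-formyl-2,6-dimethoxyphenoxy)acetate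
Conditions: K2CO3, DMF, 50 °C
Reagents that add atoms: none
Why: Williamson ether synthesis, in which the para-formyl group makes the hindered phenol acidic enough for K2CO3 and the phenoxide displaces bromide from the activated α-bromo ester, forming the O4'–C8'' bond.

Step 2
Reactants: 3 methyl 2-(4-formyl-2,6-dimethoxyphenoxy)acetate
Product: 5 2-(4-ethynyl-2,6-dimethoxyphenoxy)acetic acid, via methyl 2-(4-ethynyl-2,6-dimethoxyphenoxy)acetate 4 (not isolated)
Conditions: dimethyl (1-diazo-2-oxopropyl)phosphonate, K2CO3, MeOH, rt; then LiOH, H2O/THF, rt; then 1 M HCl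
Reagents that add atoms: dimethyl (1-diazo-2-oxopropyl)phosphonate, CC(=O)C(=[N+]=[N-])P(=O)(OC)OC; lithium hydroxide, [Li+].[OH-]
Why: Ohira–Bestmann reaction, in which methanolysis of the reagent releases the diazomethylphosphonate anion that olefinates the aldehyde and loses N2 to give the terminal alkyne (the added carbon becomes C3), followed by saponification of the methyl ester in the same flask so that the acid can be separated from neutral by-products by extraction.

Step 3
Reactants: 5 2-(4-ethynyl-2,6-dimethoxyphenoxy)acetic acid; 6 (R)-4-benzyloxazolidin-2-one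
Product: 8 (R)-4-benzyl-3-[2-(4-ethynyl-2,6-dimethoxyphenoxy)acetyl]oxazolidin-2-one, via pivalic mixed anhydride 7 (not isolated)
Conditions: PivCl, Et3N, THF, −20 °C; then 6, LiCl, −20 °C → rt
Reagents that add atoms: none
Why: N-acylation of an oxazolidinone through a pivalic mixed anhydride under LiCl/Et3N activation, the nucleophile attacking the less hindered aryloxyacetyl carbonyl.

Step 4
Reactants: 9 vanillin
Product: 10 4-(tert-butyldimethylsilyloxy)-3-methoxybenzaldehyde
Conditions: TBSCl, imidazole, CH2Cl2, rt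
Reagents that add atoms: tert-butyldimethylsilyl chloride, CC(C)(C)[Si](C)(C)Cl
Why: Standard imidazole-promoted silylation of a phenol, which masks the acidic hydroxyl before the boron aldol.

Step 5
Reactants: 8 (R)-4-benzyl-3-[2-(4-ethynyl-2,6-dimethoxyphenoxy)acetyl]oxazolidin-2-one; 10 4-(tert-butyldimethylsilyloxy)-3-methoxybenzaldehyde
Product: 12 (R)-4-benzyl-3-[(2R,3S)-3-[4-(tert-butyldimethylsilyloxy)-3-methoxyphenyl]-2-(4-ethynyl-2,6-dimethoxyphenoxy)-3-hydroxypropanoyl]oxazolidin-2-one, via dibutylboron Z-enolate 11 (not isolated)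
Conditions: Bu2BOTf, i-Pr2NEt, CH2Cl2, −78 → 0 °C; then 10, −78 °C → rt; pH 7 buffer, MeOH, 30% H2O2, 0 °C
Reagents that add atoms: none
Why: Evans syn-aldol reaction, in which soft enolisation gives the Z-boron enolate that adds to the aldehyde through a closed chair transition state on the enolate face opposite the benzyl group of the (R)-auxiliary, so that C8'' is set with its final configuration (2R in the imide) and C7'' as the syn (3S) carbinol.

Step 6
Reactants: 12 the syn-aldol adduct
Product: 13 (R)-4-benzyl-3-[(2R,3R)-3-[4-(tert-butyldimethylsilyloxy)-3-methoxyphenyl]-2-(4-ethynyl-2,6-dimethoxyphenoxy)-3-(4-nitrobenzoyloxy)propanoyl]oxazolidin-2-one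
Conditions: 4-nitrobenzoic acid, PPh3, DIAD, toluene, 0 °C → rt
Reagents that add atoms: 4-nitrobenzoic acid, OC(=O)c1ccc(cc1)[N+](=O)[O-]
Why: Mitsunobu reaction, in which the benzylic hydroxyl is activated by PPh3/DIAD and displaced by 4-nitrobenzoate in an SN2 process that inverts C7'' to R (anti, erythro series), ionisation being disfavoured by the adjacent electron-withdrawing imide carbonyl and aryloxy group.

Step 7
Reactants: 13 the inverted 4-nitrobenzoate
Product: 14 (1R,2S)-1-[4-(tert-butyldimethylsilyloxy)-3-methoxyphenyl]-2-(4-ethynyl-2,6-dimethoxyphenoxy)propane-1,3-diol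
Conditions: LiBH4, MeOH, THF, 0 °C → rt
Reagents that add atoms: none
Why: Hydride reduction with LiBH4 cleaves the N-acyl oxazolidinone to the primary alcohol (C9'') and the activated 4-nitrobenzoate to the benzylic alcohol by acyl–oxygen cleavage, so neither stereocentre is touched and the auxiliary is recovered.

Step 8
Reactants: 14 the erythro diol
Product: 15 (2S,3R)-3-[4-(tert-butyldimethylsilyloxy)-3-methoxyphenyl]-2-(4-ethynyl-2,6-dimethoxyphenoxy)-3-hydroxypropyl acetate
Conditions: AcCl (1.05 equiv), 2,4,6-collidine, CH2Cl2, −78 °C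
Reagents that add atoms: acetyl chloride, CC(Cl)=O
Why: Selective acylation, since at −78 °C with the hindered base collidine the unhindered primary hydroxyl should be acetylated much faster than the secondary benzylic hydroxyl.

Step 9
Reactants: 15 the γ-acetate
Product: 16 (2S,3R)-3-(tert-butyldimethylsilyloxy)-3-[4-(tert-butyldimethylsilyloxy)-3-methoxyphenyl]-2-(4-ethynyl-2,6-dimethoxyphenoxy)propyl acetate
Conditions: TBSOTf, 2,6-lutidine, CH2Cl2, −78 → 0 °C
Reagents that add atoms: tert-butyldimethylsilyl triflate, CC(C)(C)[Si](C)(C)OS(=O)(=O)C(F)(F)F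
Why: Silyl triflate/lutidine silylation of a hindered secondary alcohol at low temperature, which blocks the benzylic oxygen against acetyl migration and against acylation in the carbonylation.

Step 10
Reactants: 17 phloroglucinol
Product: 18 2-iodobenzene-1,3,5-triol
Conditions: I2 (1.0 equiv), NaHCO3, THF/H2O, 0 °C
Reagents that add atoms: iodine, II
Why: Electrophilic aromatic iodination of a highly activated arene whose three ring positions are equivalent, so one equivalent of I2 with NaHCO3 as acid scavenger should stop at the mono-iodide, which is used at once.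

Step 11
Reactants: 18 2-iodobenzene-1,3,5-triol
Product: 19 2-iodobenzene-1,3,5-triyl triacetate
Conditions: Ac2O, pyridine, DMAP (cat.), CH2Cl2, 0 °C → rt
Reagents that add atoms: acetic anhydride, CC(=O)OC(C)=O
Why: Pyridine/DMAP-catalysed O-acetylation of the three phenols, which stabilises the electron-rich iodide and stores the ortho oxygen nucleophile in latent form.

Step 12
Reactants: 19 2-iodobenzene-1,3,5-triyl triacetate; 20 carbon monoxide; 16 the bis-silylated ring B alkyne
Product: 23 2-{4-[(1R,2S)-3-acetoxy-1-(tert-butyldimethylsilyloxy)-1-[4-(tert-butyldimethylsilyloxy)-3-methoxyphenyl]propan-2-yloxy]-3,5-dimethoxyphenyl}-5,7-dihydroxy-4H-chromen-4-one, via triacetoxyaryl ynone 21 (not isolated), via diethylamino enone 22 (not isolated)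
Conditions: PdCl2(PPh3)2 (5 mol %), CO (1 atm), Et2NH/THF, 40 °C, no copper salt
Reagents that add atoms: none
Why: Zerovalent palladium formed from PdCl2(PPh3)2 inserts into the C–I bond of 19, and CO insertion, alkynyl transfer from 16 and reductive elimination give ynone 21 (bonds C4a–C4 and C4–C3); Et2NH then adds to the ynone and aminolyses the three aryl acetates to give enaminone 22, whose ortho phenoxide attacks C2 and expels Et2NH (bond O1–C2). The closest known reaction type is the carbonylative Sonogashira coupling–cyclisation of ortho-iodophenols or their acetates with arylacetylenes in a secondary amine, which gives flavones. Ring C closes in the 6-endo mode by conjugate addition–elimination at the β-carbon of the amino enone, not by 5-exo attack, which would lead to an aurone. No stereocentre is formed, and C7'' and C8'' are remote from the reacting atoms and carry no acidic hydrogen, so they should pass unchanged. The step needs carbonylative rather than direct coupling, which the CO atmosphere and the absence of copper should secure; it needs 6-endo closure, which the amine adduct secures; and it needs cleavage of aryl but not alkyl acetate, which the far higher reactivity of phenyl esters towards Et2NH at 40 °C should secure. The twofold symmetry of ring A about the C–I axis makes both ortho oxygens equivalent, so only the 5,7-dihydroxyflavone can form.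

Step 13
Reactants: 23 the flavone bis-silyl ether
Product: 24 (2S,3R)-2-[4-(5,7-dihydroxy-4-oxo-4H-chromen-2-yl)-2,6-dimethoxyphenoxy]-3-hydroxy-3-(4-hydroxy-3-methoxyphenyl)propyl acetate (CNP0157817.1)
Conditions: HF·pyridine, pyridine, THF, 0 °C → rt
Reagents that add atoms: none
Why: Fluoride-mediated desilylation, in which HF·pyridine cleaves the aryl and the benzylic silyl ethers at Si–O under buffered, mildly acidic conditions that leave the primary acetate in place and avoid base-induced 1,3-acetyl migration, so C7'' and C8'' keep their configuration.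

**Compound list**

1 | syringaldehyde (4-hydroxy-3,5-dimethoxybenzaldehyde) | COc1cc(C=O)cc(OC)c1O | starting material
2 | methyl bromoacetate | COC(=O)CBr | starting material
3 | methyl 2-(4-formyl-2,6-dimethoxyphenoxy)acetate | COC(=O)COc1c(OC)cc(C=O)cc1OC | intermediate
4 | methyl 2-(4-ethynyl-2,6-dimethoxyphenoxy)acetate (not isolated) | COC(=O)COc1c(OC)cc(C#C)cc1OC | intermediate
5 | 2-(4-ethynyl-2,6-dimethoxyphenoxy)acetic acid | OC(=O)COc1c(OC)cc(C#C)cc1OC | intermediate
6 | (R)-4-benzyloxazolidin-2-one | O=C1OC[C@@H](Cc2ccccc2)N1 | starting material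
7 | 2-(4-ethynyl-2,6-dimethoxyphenoxy)acetic pivalic anhydride (not isolated) | CC(C)(C)C(=O)OC(=O)COc1c(OC)cc(C#C)cc1OC | intermediate
8 | (R)-4-benzyl-3-[2-(4-ethynyl-2,6-dimethoxyphenoxy)acetyl]oxazolidin-2-one | C#Cc1cc(OC)c(OCC(=O)N2C(=O)OC[C@H]2Cc2ccccc2)c(OC)c1 | intermediate
9 | vanillin (4-hydroxy-3-methoxybenzaldehyde) | COc1cc(C=O)ccc1O | starting material
10 | 4-(tert-butyldimethylsilyloxy)-3-methoxybenzaldehyde | COc1cc(C=O)ccc1O[Si](C)(C)C(C)(C)C | intermediate
11 | dibutylboron (Z)-enolate of imide 8 (not isolated) | CCCCB(CCCC)O/C(=C\Oc1c(OC)cc(C#C)cc1OC)N1C(=O)OC[C@H]1Cc1ccccc1 | intermediate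
12 | (R)-4-benzyl-3-[(2R,3S)-3-[4-(tert-butyldimethylsilyloxy)-3-methoxyphenyl]-2-(4-ethynyl-2,6-dimethoxyphenoxy)-3-hydroxypropanoyl]oxazolidin-2-one (syn adduct) | COc1cc([C@H](O)[C@H](C(=O)N2C(=O)OC[C@H]2Cc2ccccc2)Oc2c(OC)cc(C#C)cc2OC)ccc1O[Si](C)(C)C(C)(C)C | intermediate
13 | (R)-4-benzyl-3-[(2R,3R)-3-[4-(tert-butyldimethylsilyloxy)-3-methoxyphenyl]-2-(4-ethynyl-2,6-dimethoxyphenoxy)-3-(4-nitrobenzoyloxy)propanoyl]oxazolidin-2-one (anti ester) | COc1cc([C@@H](OC(=O)c2ccc(cc2)[N+](=O)[O-])[C@H](C(=O)N2C(=O)OC[C@H]2Cc2ccccc2)Oc2c(OC)cc(C#C)cc2OC)ccc1O[Si](C)(C)C(C)(C)C | intermediate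
14 | (1R,2S)-1-[4-(tert-butyldimethylsilyloxy)-3-methoxyphenyl]-2-(4-ethynyl-2,6-dimethoxyphenoxy)propane-1,3-diol (erythro) | COc1cc([C@@H](O)[C@H](CO)Oc2c(OC)cc(C#C)cc2OC)ccc1O[Si](C)(C)C(C)(C)C | intermediate
15 | (2S,3R)-3-[4-(tert-butyldimethylsilyloxy)-3-methoxyphenyl]-2-(4-ethynyl-2,6-dimethoxyphenoxy)-3-hydroxypropyl acetate | COc1cc([C@@H](O)[C@H](COC(C)=O)Oc2c(OC)cc(C#C)cc2OC)ccc1O[Si](C)(C)C(C)(C)C | intermediate
16 | (2S,3R)-3-(tert-butyldimethylsilyloxy)-3-[4-(tert-butyldimethylsilyloxy)-3-methoxyphenyl]-2-(4-ethynyl-2,6-dimethoxyphenoxy)propyl acetate | COc1cc([C@@H](O[Si](C)(C)C(C)(C)C)[C@H](COC(C)=O)Oc2c(OC)cc(C#C)cc2OC)ccc1O[Si](C)(C)C(C)(C)C | intermediate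
17 | phloroglucinol (benzene-1,3,5-triol) | Oc1cc(O)cc(O)c1 | starting material
18 | 2-iodobenzene-1,3,5-triol | Oc1cc(O)c(I)c(O)c1 | intermediate
19 | 2-iodobenzene-1,3,5-triyl triacetate | CC(=O)Oc1cc(OC(C)=O)c(I)c(OC(C)=O)c1 | intermediate
20 | carbon monoxide | [C-]#[O+] | starting material
21 | 2-[3-(4-{[(1R,2S)-3-acetoxy-1-(tert-butyldimethylsilyloxy)-1-[4-(tert-butyldimethylsilyloxy)-3-methoxyphenyl]propan-2-yl]oxy}-3,5-dimethoxyphenyl)prop-2-ynoyl]benzene-1,3,5-triyl triacetate (not isolated) | COc1cc([C@@H](O[Si](C)(C)C(C)(C)C)[C@H](COC(C)=O)Oc2c(OC)cc(C#CC(=O)c3c(OC(C)=O)cc(OC(C)=O)cc3OC(C)=O)cc2OC)ccc1O[Si](C)(C)C(C)(C)C | intermediate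
22 | (E)-3-(diethylamino)-1-(2,4,6-trihydroxyphenyl)prop-2-en-1-one carrying at C3 the same 4-alkoxy-3,5-dimethoxyphenyl group as 21 (not isolated) | COc1cc([C@@H](O[Si](C)(C)C(C)(C)C)[C@H](COC(C)=O)Oc2c(OC)cc(/C(=C\C(=O)c3c(O)cc(O)cc3O)N(CC)CC)cc2OC)ccc1O[Si](C)(C)C(C)(C)C | intermediate
23 | 2-{4-[(1R,2S)-3-acetoxy-1-(tert-butyldimethylsilyloxy)-1-[4-(tert-butyldimethylsilyloxy)-3-methoxyphenyl]propan-2-yloxy]-3,5-dimethoxyphenyl}-5,7-dihydroxy-4H-chromen-4-one | COc1cc([C@@H](O[Si](C)(C)C(C)(C)C)[C@H](COC(C)=O)Oc2c(OC)cc(-c3cc(=O)c4c(O)cc(O)cc4o3)cc2OC)ccc1O[Si](C)(C)C(C)(C)C | intermediate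
24 | (2S,3R)-2-[4-(5,7-dihydroxy-4-oxo-4H-chromen-2-yl)-2,6-dimethoxyphenoxy]-3-hydroxy-3-(4-hydroxy-3-methoxyphenyl)propyl acetate | COc1cc([C@@H](O)[C@H](COC(C)=O)Oc2c(OC)cc(-c3cc(=O)c4c(O)cc(O)cc4o3)cc2OC)ccc1O | target

**Totals**

Total step count: 13.
Longest linear sequence: 10 steps (1, 2, 3, 5, 6, 7, 8, 9, 12, 13, from syringaldehyde).

**Steps most likely to fail**

Step 6. The activated benzylic C–O bond may ionise at the electron-rich carbon, which would erode the inversion. β-Elimination towards the α-aryloxy cinnamoyl imide may also compete, here or during the hydride cleavage of step 7. The fallback sets out from 12 and replaces inversion by oxidation and reduction. LiBH4 (MeOH, THF, 0 °C) should give the threo diol (1S,2S)-1-[4-(tert-butyldimethylsilyloxy)-3-methoxyphenyl]-2-(4-ethynyl-2,6-dimethoxyphenoxy)propane-1,3-diol F1. DDQ in CH2Cl2 should then oxidise only the benzylic hydroxyl to (S)-1-[4-(tert-butyldimethylsilyloxy)-3-methoxyphenyl]-2-(4-ethynyl-2,6-dimethoxyphenoxy)-3-hydroxypropan-1-one F2. Chelation-controlled reduction with Zn(BH4)2 in Et2O at −78 °C should favour the erythro diol, which is separated from residual threo isomer (recycled as F1). The route is rejoined at 14.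

Step 12. The aryl acetates may be aminolysed before oxidative addition, which would leave an electron-rich iodophenol prone to protodeiodination. Et2NH may also capture the acyl–palladium intermediate, or coupling may occur without CO uptake. The fallback sets out from 16 and from commercial 2,4,6-trihydroxybenzoic acid (OC(=O)c1c(O)cc(O)cc1O), and forms the C4a–C4 bond before the coupling. Peracetylation (Ac2O, pyridine, 0 °C) should give 2,4,6-triacetoxybenzoic acid F3. Oxalyl chloride with catalytic DMF in CH2Cl2 should give 2,4,6-triacetoxybenzoyl chloride F4. Acyl Sonogashira coupling of F4 with 16 (PdCl2(PPh3)2, CuI, Et3N, THF, rt) should give ynone 21, now isolated. Et2NH in THF at 40 °C then converts 21 through 22 into 23. The route is rejoined at 21.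

Step 8. The benzylic hydroxyl may be acetylated as well, or the acetyl group may migrate from the primary to the benzylic oxygen before silylation. The fallback sets out from 14 and uses protection and deprotection instead of direct differentiation. TBSOTf and 2,6-lutidine (excess, CH2Cl2, 0 °C) should give tert-butyl{4-[(1R,2S)-1,3-bis(tert-butyldimethylsilyloxy)-2-(4-ethynyl-2,6-dimethoxyphenoxy)propyl]-2-methoxyphenoxy}dimethylsilane F5. HF·pyridine in pyridine/THF at 0 °C should cleave only the primary silyl ether to give (2S,3R)-3-(tert-butyldimethylsilyloxy)-3-[4-(tert-butyldimethylsilyloxy)-3-methoxyphenyl]-2-(4-ethynyl-2,6-dimethoxyphenoxy)propan-1-ol F6. Ac2O, pyridine and DMAP then give 16, where the route is rejoined without passing through 15.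

**Further compounds**

F1 | step 6 | (1S,2S)-1-[4-(tert-butyldimethylsilyloxy)-3-methoxyphenyl]-2-(4-ethynyl-2,6-dimethoxyphenoxy)propane-1,3-diol (threo) | COc1cc([C@H](O)[C@H](CO)Oc2c(OC)cc(C#C)cc2OC)ccc1O[Si](C)(C)C(C)(C)C
F2 | step 6 | (S)-1-[4-(tert-butyldimethylsilyloxy)-3-methoxyphenyl]-2-(4-ethynyl-2,6-dimethoxyphenoxy)-3-hydroxypropan-1-one | COc1cc(C(=O)[C@H](CO)Oc2c(OC)cc(C#C)cc2OC)ccc1O[Si](C)(C)C(C)(C)C
F3 | step 12 | 2,4,6-triacetoxybenzoic acid | CC(=O)Oc1cc(OC(C)=O)c(C(O)=O)c(OC(C)=O)c1
F4 | step 12 | 2,4,6-triacetoxybenzoyl chloride | CC(=O)Oc1cc(OC(C)=O)c(C(Cl)=O)c(OC(C)=O)c1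
F5 | step 8 | tert-butyl{4-[(1R,2S)-1,3-bis(tert-butyldimethylsilyloxy)-2-(4-ethynyl-2,6-dimethoxyphenoxy)propyl]-2-methoxyphenoxy}dimethylsilane | COc1cc([C@@H](O[Si](C)(C)C(C)(C)C)[C@H](CO[Si](C)(C)C(C)(C)C)Oc2c(OC)cc(C#C)cc2OC)ccc1O[Si](C)(C)C(C)(C)C
F6 | step 8 | (2S,3R)-3-(tert-butyldimethylsilyloxy)-3-[4-(tert-butyldimethylsilyloxy)-3-methoxyphenyl]-2-(4-ethynyl-2,6-dimethoxyphenoxy)propan-1-ol | COc1cc([C@@H](O[Si](C)(C)C(C)(C)C)[C@H](CO)Oc2c(OC)cc(C#C)cc2OC)ccc1O[Si](C)(C)C(C)(C)C
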